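## Retrosynthetic overview
1. Target ⇒ (2S)-8,5'-diallyl-7,3',4'-trihydroxyflavanone. Both prenyl groups are made last from allyl groups by one double cross-metathesis under neutral conditions.
2. Diallylflavanone ⇒ unprotected (E)-3',5-diallyl-2',4',3,4-tetrahydroxychalcone. The key disconnection is O1–C2, closed by a catalytic enantioselective oxa-Michael addition that forms ring C and sets C-2.
3. Chalcone ⇒ 3-allyl-2,4-dihydroxyacetophenone + 3-allyl-4,5-dihydroxybenzaldehyde, joined by acid Claisen–Schmidt condensation without protecting groups.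
4. Each allylphenol ⇒ O-allylation and aromatic Claisen rearrangement of 2,4-dihydroxyacetophenone or 3,4-dihydroxybenzaldehyde.
5. Ring order: rings A and B are bought, and ring C is the only ring made (step 6).

Assumption: the sense of induction of the new catalyst cannot be known in advance, so the (S,S)-catalyst is written as the one giving (2S). The first run is checked by chiral HPLC and circular dichroism (2S: positive band near 330 nm, negative near 290 nm). If it shows the opposite sense, the mirror-image catalyst from (R)-BINOL is used with no other change.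

## Route

Step 1
Reactants: 1 2,4-dihydroxyacetophenone; 2 allyl bromide
Product: 3 4-allyloxy-2-hydroxyacetophenone
Conditions: allyl bromide (1.1 equiv), K2CO3 (1.2 equiv), acetone, reflux, 6 h
Reagents that add atoms: allyl bromide, C=CCBr
Why: Williamson ether synthesis; the 4-OH is the more acidic and unhindered phenol, while the 2-OH is locked in a hydrogen bond to the ketone, so mono-O-allylation at O-4 is selective.

Step 2
Reactants: 3 4-allyloxy-2-hydroxyacetophenone
Product: 5 3-allyl-2,4-dihydroxyacetophenone, via ortho-dienone 4 (not isolated)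
Conditions: N,N-diethylaniline, 210 °C, N2, 5 h; acid wash, crystallisation
Reagents that add atoms: none
Why: Aromatic Claisen rearrangement ([3,3] shift, then tautomerisation of dienone 4); the chelated 2-hydroxyaryl ketone raises C3=C4 double-bond character, so the allyl group goes mainly to C-3 between the two oxygens, a long-established selectivity for this substrate.

Step 3
Reactants: 6 3,4-dihydroxybenzaldehyde; 2 allyl bromide
Product: 7 4-allyloxy-3-hydroxybenzaldehyde
Conditions: allyl bromide (1.1 equiv), NaHCO3 (1.5 equiv), DMF, 40 °C, 20 h, N2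
Reagents that add atoms: allyl bromide, C=CCBr
Why: Williamson ether synthesis under weak-base control; only the 4-OH (para to CHO, a vinylogous acid) is deprotonated by NaHCO3, which gives the known 4-O-selective monoalkylation of this catechol.

Step 4
Reactants: 7 4-allyloxy-3-hydroxybenzaldehyde
Product: 9 3-allyl-4,5-dihydroxybenzaldehyde, via ortho-dienone 8 (not isolated)
Conditions: N,N-diethylaniline, 195 °C, N2, 3 h
Reagents that add atoms: none
Why: Aromatic Claisen rearrangement; of the two positions ortho to O-4, one carries OH and cannot rearomatise, so only the free position gives a stable product, as in the analogous O-allylvanillin rearrangement.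

Step 5
Reactants: 5 3-allyl-2,4-dihydroxyacetophenone; 9 3-allyl-4,5-dihydroxybenzaldehyde
Product: 11 (E)-1-(3-allyl-2,4-dihydroxyphenyl)-3-(3-allyl-4,5-dihydroxyphenyl)prop-2-en-1-one, via aldol adduct 10 (not isolated)
Conditions: HCl (3 mol/L in EtOH), 0 °C to rt, 24 h, N2; crystallise the orange chalcone
Reagents that add atoms: none
Why: Acid-catalysed Claisen–Schmidt (crossed aldol) condensation; the enol of 5 adds to protonated 9 and aldol 10 loses water through its p-hydroxybenzylic cation to give the E-enone, acid avoids the unreactive phenoxides and catechol autoxidation seen with base, and terminal allyl groups tolerate ethanolic HCl at room temperature where prenyl groups would not.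

Step 6
Reactants: 11 (E)-1-(3-allyl-2,4-dihydroxyphenyl)-3-(3-allyl-4,5-dihydroxyphenyl)prop-2-en-1-one
Product: 13 (2S)-8-allyl-2-(3-allyl-4,5-dihydroxyphenyl)-7-hydroxychroman-4-one, via enol 12 (not isolated)
Conditions: (S,S)-imidodiphosphorimidate acid HN[P(=NSO2CF3)((S)-3,3'-Ar2-BINOLate)]2, Ar = 3,5-(CF3)2C6H3 (5 mol %), CH2Cl2/Et2O 5:1 (0.05 mol/L), 0 °C, argon, dark; stop at ca. 85–90% conversion, filter through silica, recycle recovered 11
Reagents that add atoms: none
Why: Proposed new method: enantioselective Brønsted-acid-catalysed 6-endo-trig oxa-Michael closure of an unactivated, fully unprotected 2'-hydroxychalcone, in which the strong confined acid protonates the ketone (the ring B 4-OH and 3-OH donors make this vinylogous p-quinone-methide-type cation easy to reach), breaking the 2'-OH···O=C chelate, while the chiral anion stays hydrogen-bonded to both C=OH+ and the 2'-OH, holds the enone in the s-trans conformer needed for closure and lets the phenol oxygen reach only the Si face of C-beta to give enol 12, which is ketonised in the same pocket to (2S)-13; ring opening is slower than closure by roughly the equilibrium constant times the selectivity factor, so stopping before full equilibration keeps the ee, monosubstituted allyl groups are not protonated here whereas o-prenylphenols would close to chromans (hence this step comes before step 7), and the closest known reaction types are chiral phosphoric acid catalysed intramolecular oxa-Michael additions to cyclohexadienones and unsaturated thioesters, confined-acid Nazarov cyclisations of simple divinyl ketones, and thiourea–cinchona closure of ester-activated chalcones.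

Step 7
Reactants: 13 (2S)-8-allyl-2-(3-allyl-4,5-dihydroxyphenyl)-7-hydroxychroman-4-one; 14 2-methyl-2-butene
Product: 17 (2S)-2-[3,4-dihydroxy-5-(3-methylbut-2-en-1-yl)phenyl]-7-hydroxy-8-(3-methylbut-2-en-1-yl)chroman-4-one, via 8-prenyl mono-metathesis product 15 (not isolated), via 5'-prenyl mono-metathesis product 16 (not isolated)
Conditions: second-generation Grubbs catalyst RuCl2(=CHPh)(PCy3)(SIMes) (2 × 3 mol %), 2-methyl-2-butene/CH2Cl2 1:1, 38 °C, sealed tube, argon, 12 h; neutral work-up, silica
Reagents that add atoms: 2-methyl-2-butene, CC=C(C)C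
Why: Olefin cross-metathesis of terminal allylarenes with 2-methyl-2-butene as isopropylidene donor is the standard allyl-to-prenyl conversion and tolerates ketones and free phenols; it runs under neutral conditions, so the base-sensitive C-2 stereocentre is not touched.

## Compound list
1 | 2,4-dihydroxyacetophenone | CC(=O)c1ccc(O)cc1O | starting material
2 | allyl bromide | C=CCBr | starting material
3 | 4-allyloxy-2-hydroxyacetophenone | CC(=O)c1ccc(OCC=C)cc1O | intermediate
4 | 4-acetyl-6-allyl-5-hydroxycyclohexa-2,4-dien-1-one (racemic ortho-dienone, not isolated) | CC(=O)C1=C(O)C(CC=C)C(=O)C=C1 | intermediate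
5 | 3-allyl-2,4-dihydroxyacetophenone | CC(=O)c1ccc(O)c(CC=C)c1O | intermediate
6 | 3,4-dihydroxybenzaldehyde | O=Cc1ccc(O)c(O)c1 | starting material
7 | 4-allyloxy-3-hydroxybenzaldehyde | O=Cc1ccc(OCC=C)c(O)c1 | intermediate
8 | 3-allyl-5-hydroxy-4-oxocyclohexa-1,5-diene-1-carbaldehyde (racemic ortho-dienone, not isolated) | O=CC1=CC(CC=C)C(=O)C(O)=C1 | intermediate
9 | 3-allyl-4,5-dihydroxybenzaldehyde | O=Cc1cc(O)c(O)c(CC=C)c1 | intermediate
10 | 1-(3-allyl-2,4-dihydroxyphenyl)-3-(3-allyl-4,5-dihydroxyphenyl)-3-hydroxypropan-1-one (racemic aldol adduct, not isolated) | C=CCc1cc(C(O)CC(=O)c2ccc(O)c(CC=C)c2O)cc(O)c1O | intermediate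
11 | (E)-1-(3-allyl-2,4-dihydroxyphenyl)-3-(3-allyl-4,5-dihydroxyphenyl)prop-2-en-1-one | C=CCc1cc(/C=C/C(=O)c2ccc(O)c(CC=C)c2O)cc(O)c1O | intermediate
12 | (2S)-8-allyl-2-(3-allyl-4,5-dihydroxyphenyl)-2H-chromene-4,7-diol (enol, not isolated) | C=CCc1cc([C@@H]2C=C(O)c3ccc(O)c(CC=C)c3O2)cc(O)c1O | intermediate
13 | (2S)-8-allyl-2-(3-allyl-4,5-dihydroxyphenyl)-7-hydroxychroman-4-one | C=CCc1cc([C@@H]2CC(=O)c3ccc(O)c(CC=C)c3O2)cc(O)c1O | intermediate
14 | 2-methyl-2-butene | CC=C(C)C | starting material
15 | (2S)-2-(3-allyl-4,5-dihydroxyphenyl)-7-hydroxy-8-(3-methylbut-2-en-1-yl)chroman-4-one (not isolated) | C=CCc1cc([C@@H]2CC(=O)c3ccc(O)c(CC=C(C)C)c3O2)cc(O)c1O | intermediate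
16 | (2S)-8-allyl-2-[3,4-dihydroxy-5-(3-methylbut-2-en-1-yl)phenyl]-7-hydroxychroman-4-one (not isolated) | CC(C)=CCc1cc([C@@H]2CC(=O)c3ccc(O)c(CC=C)c3O2)cc(O)c1O | intermediate
17 | (2S)-2-[3,4-dihydroxy-5-(3-methylbut-2-en-1-yl)phenyl]-7-hydroxy-8-(3-methylbut-2-en-1-yl)chroman-4-one | CC(C)=CCc1cc([C@@H]2CC(=O)c3ccc(O)c(CC=C(C)C)c3O2)cc(O)c1O | target

## Step count and risks
Total steps: 7. Longest linear sequence: 5 (steps 1, 2, 5, 6, 7 or steps 3, 4, 5, 6, 7). No protecting groups are used. Compound 5 is also listed in supplier catalogues; I have not checked its current price or stock. Buying it would lower the total to 5 without changing the longest linear sequence.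

**Risk 1 (step 6, the proposed new step).**
- The four phenolic OH groups and the ether cosolvent may blunt the acid and make closure slow.
- The ee may be only moderate.
- Intermolecular Friedel–Crafts-type addition of an electron-rich ring to the protonated enone may compete.
- Fallback (known chemistry), setting out from 11 and coming back at 13: 11 is closed with NaOAc in refluxing EtOH, the classical base-mediated oxa-Michael equilibration. This gives racemic 8-allyl-2-(3-allyl-4,5-dihydroxyphenyl)-7-hydroxychroman-4-one F1. It is resolved by preparative supercritical-fluid chromatography on an amylose tris(3,5-dimethylphenylcarbamate) phase. The (2S) fraction is 13. The (2R)-8-allyl-2-(3-allyl-4,5-dihydroxyphenyl)-7-hydroxychroman-4-one F2 is returned to the NaOAc equilibration, which racemises it through 11, and is resolved again.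

**Risk 2 (step 7).**
- The free catechol may bind ruthenium.
- The o-allylphenols may isomerise to propenylarenes before both metatheses are complete.
- Fallback, setting out from 13 and coming back at 17: 13 is silylated (TBSCl, imidazole, DMF, 0 °C to rt). This gives (2S)-8-allyl-2-[3-allyl-4,5-bis(tert-butyldimethylsilyloxy)phenyl]-7-(tert-butyldimethylsilyloxy)chroman-4-one F3. Cross-metathesis of this lipophilic, non-chelating substrate with 14 and RuCl2(=CHPh)(PCy3)(SIMes) gives the corresponding (2S)-tris-O-TBS diprenylflavanone F4. The silyl groups are removed with Et3N·3HF in THF, which is slightly acidic, so the ring does not open and C-2 does not racemise. This delivers 17.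

**Risk 3 (step 5).**
- Condensation of two free polyphenols may stall.
- Part of 11 may close to racemic flavanone. That material must be removed, or it lowers the ee after step 6.
- Fallback, setting out from 5 and 9 and coming back at 11:
  - 5 with MOMCl and K2CO3 in acetone (the chelated 2-OH stays free) gives 1-[3-allyl-2-hydroxy-4-(methoxymethoxy)phenyl]ethanone F5.
  - 9 with MOMCl and iPr2NEt in CH2Cl2 gives 3-allyl-4,5-bis(methoxymethoxy)benzaldehyde F6.
  - Standard base Claisen–Schmidt condensation (KOH, EtOH/H2O, rt) joins them to the (E)-tris-O-methoxymethyl chalcone F7.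
  - HCl in MeOH at 40 °C, which the allyl groups tolerate, releases 11.

Further compounds
F1 | step 6 | racemic 8-allyl-2-(3-allyl-4,5-dihydroxyphenyl)-7-hydroxychroman-4-one | C=CCc1cc(C2CC(=O)c3ccc(O)c(CC=C)c3O2)cc(O)c1O
F2 | step 6 | (2R)-8-allyl-2-(3-allyl-4,5-dihydroxyphenyl)-7-hydroxychroman-4-one | C=CCc1cc([C@H]2CC(=O)c3ccc(O)c(CC=C)c3O2)cc(O)c1O
F3 | step 7 | (2S)-8-allyl-2-[3-allyl-4,5-bis(tert-butyldimethylsilyloxy)phenyl]-7-(tert-butyldimethylsilyloxy)chroman-4-one | C=CCc1cc([C@@H]2CC(=O)c3ccc(O[Si](C)(C)C(C)(C)C)c(CC=C)c3O2)cc(O[Si](C)(C)C(C)(C)C)c1O[Si](C)(C)C(C)(C)C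
F4 | step 7 | (2S)-2-[3,4-bis(tert-butyldimethylsilyloxy)-5-(3-methylbut-2-en-1-yl)phenyl]-7-(tert-butyldimethylsilyloxy)-8-(3-methylbut-2-en-1-yl)chroman-4-one | CC(C)=CCc1cc([C@@H]2CC(=O)c3ccc(O[Si](C)(C)C(C)(C)C)c(CC=C(C)C)c3O2)cc(O[Si](C)(C)C(C)(C)C)c1O[Si](C)(C)C(C)(C)C
F5 | step 5 | 1-[3-allyl-2-hydroxy-4-(methoxymethoxy)phenyl]ethanone | CC(=O)c1ccc(OCOC)c(CC=C)c1O
F6 | step 5 | 3-allyl-4,5-bis(methoxymethoxy)benzaldehyde | O=Cc1cc(OCOC)c(OCOC)c(CC=C)c1
F7 | step 5 | (E)-1-[3-allyl-2-hydroxy-4-(methoxymethoxy)phenyl]-3-[3-allyl-4,5-bis(methoxymethoxy)phenyl]prop-2-en-1-one | C=CCc1cc(/C=C/C(=O)c2ccc(OCOC)c(CC=C)c2O)cc(OCOC)c1OCOC
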